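**Retrosynthetic overview**
1. Target acid ⇐ Pinnick oxidation of the hydrindene aldehyde 27.
2. Both rings are formed last and together: a biomimetic type‑I intramolecular Diels–Alder (IMDA) of the acyclic (2E,4Z,6S,7E,9E,11E,13E)-hexaenal 26 closes the cyclopentene (C3a–C7a) and the cyclohexene (C4–C5) in one step.
3. Hexaenol 25 ⇐ Negishi sp²–sp² coupling (C8–C9) of a trienylalane (from dienyne 24) with vinyl iodide 18.
4. 18 ⇐ (R)-Roche ester: E-vinyl iodide by Corey–Fuchs / MeI / hydrozirconation–iodination; (2E,4Z)-dienol by Still–Gennari then Wittig.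
5. 24 ⇐ (E)-β-bromostyrene by two ethynylation / Zr-catalysed carboalumination iterations.

Assumptions: the target is (1R,3aR,4R,5S,7aS) with a 1E,3E side chain (read from the SMILES). The one-pot oxidation/IMDA is counted as one step, with dienal 26 not isolated. All polyene steps are run in the dark with BHT. Nothing here has been run; the IMDA selectivity is predicted from first principles, not from a known result.

**Route**

Step 1
Reactants: 1 methyl (R)-3-hydroxy-2-methylpropanoate; 2 tert-butyldimethylsilyl chloride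
Product: 3 methyl (R)-3-[(tert-butyldimethylsilyl)oxy]-2-methylpropanoate
Conditions: TBSCl, imidazole, CH2Cl2, 0 °C → rt
Reagents that add atoms: TBSCl, CC(C)(C)[Si](C)(C)Cl
Why: Silyl protection of the primary alcohol for the hydride and organolithium steps; the chiral-pool stereocentre (the only one carried into the IMDA) is untouched.

Step 2
Reactants: 3
Product: 4 (R)-3-[(tert-butyldimethylsilyl)oxy]-2-methylpropanal
Conditions: DIBAL-H (1.1 equiv), CH2Cl2, −78 °C; MeOH, Rochelle salt
Reagents that add atoms: none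
Why: Low-temperature DIBAL half-reduction stops at the aluminium hemiacetal and gives the aldehyde without epimerisation.

Step 3
Reactants: 4; 5 carbon tetrabromide
Product: 6 (S)-tert-butyl[(4,4-dibromo-2-methylbut-3-en-1-yl)oxy]dimethylsilane
Conditions: CBr4, PPh3, 2,6-lutidine, CH2Cl2, 0 °C
Reagents that add atoms: CBr4, BrC(Br)(Br)Br
Why: Corey–Fuchs (Ramirez) dibromo-olefination is non-basic, so the α-stereocentre survives.

Step 4
Reactants: 6; 7 iodomethane
Product: 8 (S)-tert-butyldimethyl[(2-methylpent-3-yn-1-yl)oxy]silane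
Conditions: n-BuLi (2.2 equiv), THF, −78 °C; then MeI, −78 °C → rt
Reagents that add atoms: MeI, CI
Why: Second stage of the Corey–Fuchs reaction (Li/Br exchange, Fritsch–Buttenberg–Wiechell shift) gives the lithium acetylide, which is methylated in situ.

Step 5
Reactants: 8; 9 iodine
Product: 10 (S,E)-tert-butyl[(4-iodo-2-methylpent-3-en-1-yl)oxy]dimethylsilane
Conditions: Cp2Zr(H)Cl (2.2 equiv), THF, 50 °C; then I2, THF, 0 °C
Reagents that add atoms: I2, II
Why: Schwartz hydrozirconation is a syn H–Zr addition that equilibrates Zr onto the less hindered, methyl-bearing carbon; iodinolysis with retention gives the E-trisubstituted vinyl iodide.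

Step 6
Reactants: 10
Product: 11 (S,E)-4-iodo-2-methylpent-3-en-1-ol
Conditions: TBAF, THF, 0 °C → rt
Reagents that add atoms: none
Why: Fluoride desilylation; the vinyl iodide and the stereocentre are inert.

Step 7
Reactants: 11
Product: 12 (S,E)-4-iodo-2-methylpent-3-enal
Conditions: Dess–Martin periodinane, NaHCO3, CH2Cl2, 0 °C; used crude immediately
Reagents that add atoms: none
Why: Buffered, non-basic Dess–Martin oxidation gives the epimerisation-prone α-methyl-β,γ-unsaturated aldehyde without racemisation or conjugation.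

Step 8
Reactants: 12; 13 ethyl 2-[bis(2,2,2-trifluoroethoxy)phosphoryl]propanoate
Product: 14 ethyl (2Z,4R,5E)-6-iodo-2,4-dimethylhepta-2,5-dienoate
Conditions: 13, KHMDS, 18-crown-6, THF, −78 °C; then 12, −78 °C
Reagents that add atoms: phosphonate 13, CCOC(=O)C(C)P(=O)(OCC(F)(F)F)OCC(F)(F)F
Why: Still–Gennari olefination (trifluoroethyl phosphonate, dissociated K⁺) gives the Z-trisubstituted enoate under kinetic control at −78 °C, fast enough to outrun α-epimerisation.

Step 9
Reactants: 14
Product: 15 (2Z,4R,5E)-6-iodo-2,4-dimethylhepta-2,5-dien-1-ol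
Conditions: DIBAL-H (2.5 equiv), CH2Cl2, −78 °C
Reagents that add atoms: none
Why: Clean 1,2-reduction of the enoate; vinyl iodide and Z-olefin are unaffected.

Step 10
Reactants: 15; 16 ethyl 2-(triphenylphosphoranylidene)propanoate
Product: 17 ethyl (2E,4Z,6R,7E)-8-iodo-2,4,6-trimethylnona-2,4,7-trienoate
Conditions: activated MnO2, 16 (1.5 equiv), CH2Cl2, rt → 40 °C
Reagents that add atoms: ylide 16, CCOC(=O)C(C)=P(c1ccccc1)(c1ccccc1)c1ccccc1
Why: Tandem allylic oxidation/Wittig traps the Z-enal as it forms (no Z→E drift), and the stabilised ylide gives the new 2E olefin.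

Step 11
Reactants: 17
Product: 18 (2E,4Z,6R,7E)-8-iodo-2,4,6-trimethylnona-2,4,7-trien-1-ol
Conditions: DIBAL-H (2.5 equiv), CH2Cl2, −78 °C
Reagents that add atoms: none
Why: Reduction to the dienol parks the future dienophile in an unreactive oxidation state, so the diene can be attached without premature cycloaddition.

Step 12
Reactants: 19 (E)-(2-bromovinyl)benzene; 20 ethynylmagnesium bromide
Product: 21 (E)-but-1-en-3-yn-1-ylbenzene
Conditions: 20, ZnBr2, THF, 0 °C; then 19, Pd(PPh3)4 (3 mol %), rt
Reagents that add atoms: ethynylmagnesium bromide, C#C[Mg]Br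
Why: Negishi ethynylation via ethynylzinc bromide proceeds with retention of the E-styryl geometry.

Step 13
Reactants: 21; 22 trimethylaluminium; 9 iodine
Product: 23 [(1E,3E)-4-iodo-3-methylbuta-1,3-dien-1-yl]benzene
Conditions: Me3Al (2 equiv), Cp2ZrCl2 (0.5 equiv), (CH2Cl)2, rt; then I2, THF, −30 → 0 °C
Reagents that add atoms: Me3Al, C[Al](C)C; I2, II
Why: Negishi Zr-catalysed carboalumination adds Me–Al syn with Me on the internal carbon, and iodinolysis with retention fixes the E-trisubstituted olefin.

Step 14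
Reactants: 23; 20
Product: 24 [(1E,3E)-3-methylhexa-1,3-dien-5-yn-1-yl]benzene
Conditions: 20, ZnBr2, THF; then 23, Pd(PPh3)4 (3 mol %), rt
Reagents that add atoms: ethynylmagnesium bromide, C#C[Mg]Br
Why: Second Negishi ethynylation with retention of olefin geometry gives the terminal dienyne for the next carbometalation.

Step 15
Reactants: 24; 22 trimethylaluminium; 18
Product: 25 (2E,4Z,6S,7E,9E,11E,13E)-2,4,6,8,10,12-hexamethyl-14-phenyltetradeca-2,4,7,9,11,13-hexaen-1-ol
Conditions: 24, Me3Al (2.5 equiv), Cp2ZrCl2, (CH2Cl)2, rt; then 18 (pre-treated with 1 equiv Me3Al), ZnCl2, Pd(PPh3)4 (5 mol %), THF, rt, dark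
Reagents that add atoms: Me3Al, C[Al](C)C
Why: Syn carboalumination of 24 then Al→Zn→Pd Negishi coupling with vinyl iodide 18 forms the C8–C9 bond with retention at both olefins, giving the all-E tetraene (the CIP label at C6 changes from R to S only because iodine is lost).

Step 16
Reactants: 25
Product: 27 (1R,3aR,4R,5S,7aS)-1,3,4,5,7-pentamethyl-5-[(1E,3E)-2-methyl-4-phenylbuta-1,3-dien-1-yl]-3a,4,5,7a-tetrahydro-1H-indene-4-carbaldehyde, via transient hexaenal 26
Conditions: activated MnO2, CH2Cl2, rt, dark; filter; PhMe (BHT), rt → 60 °C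
Reagents that add atoms: none
Why: Allylic oxidation unmasks the enal and triggers a type‑I IMDA forming C3a–C7a and C4–C5. A(1,3) strain with the C8 methyl makes C6–H eclipse the diene, so the dienophile adds anti to the C6 methyl; the CHO-endo/tether-exo transition state gives the trans ring fusion; the 2E and 7E,9E geometries translate stereospecifically into the two quaternary centres.

Step 17
Reactants: 27; 28 sodium chlorite
Product: 29 27-nor-zyggomphic acid B
Conditions: NaClO2, NaH2PO4, 2-methyl-2-butene (excess), t-BuOH/THF/H2O, 0 °C → rt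
Reagents that add atoms: NaClO2, [O-]Cl=O.[Na+]
Why: Pinnick (Lindgren–Kraus) oxidation converts the hindered neopentyl aldehyde to the acid without touching the alkenes (HOCl is scavenged) or any stereocentre.

**Compound list**
1 | methyl (R)-3-hydroxy-2-methylpropanoate ((R)-Roche ester) | OC[C@@H](C)C(=O)OC | starting material
2 | tert-butyldimethylsilyl chloride | CC(C)(C)[Si](C)(C)Cl | starting material (reagent)
3 | methyl (R)-3-[(tert-butyldimethylsilyl)oxy]-2-methylpropanoate | CC(C)(C)[Si](C)(C)OC[C@@H](C)C(=O)OC | intermediate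
4 | (R)-3-[(tert-butyldimethylsilyl)oxy]-2-methylpropanal | CC(C)(C)[Si](C)(C)OC[C@@H](C)C=O | intermediate
5 | carbon tetrabromide | BrC(Br)(Br)Br | starting material (reagent)
6 | (S)-tert-butyl[(4,4-dibromo-2-methylbut-3-en-1-yl)oxy]dimethylsilane | CC(C)(C)[Si](C)(C)OC[C@@H](C)C=C(Br)Br | intermediate
7 | iodomethane | CI | starting material (reagent)
8 | (S)-tert-butyldimethyl[(2-methylpent-3-yn-1-yl)oxy]silane | CC(C)(C)[Si](C)(C)OC[C@@H](C)C#CC | intermediate
9 | iodine | II | starting material (reagent)
10 | (S,E)-tert-butyl[(4-iodo-2-methylpent-3-en-1-yl)oxy]dimethylsilane | CC(C)(C)[Si](C)(C)OC[C@@H](C)/C=C(C)/I | intermediate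
11 | (S,E)-4-iodo-2-methylpent-3-en-1-ol | OC[C@@H](C)/C=C(C)/I | intermediate
12 | (S,E)-4-iodo-2-methylpent-3-enal | O=C[C@@H](C)/C=C(C)/I | intermediate
13 | ethyl 2-[bis(2,2,2-trifluoroethoxy)phosphoryl]propanoate | CCOC(=O)C(C)P(=O)(OCC(F)(F)F)OCC(F)(F)F | starting material (reagent)
14 | ethyl (2Z,4R,5E)-6-iodo-2,4-dimethylhepta-2,5-dienoate | CCOC(=O)/C(C)=C\[C@@H](C)/C=C(C)/I | intermediate
15 | (2Z,4R,5E)-6-iodo-2,4-dimethylhepta-2,5-dien-1-ol | OC/C(C)=C\[C@@H](C)/C=C(C)/I | intermediate
16 | ethyl 2-(triphenylphosphoranylidene)propanoate | CCOC(=O)C(C)=P(c1ccccc1)(c1ccccc1)c1ccccc1 | starting material (reagent)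
17 | ethyl (2E,4Z,6R,7E)-8-iodo-2,4,6-trimethylnona-2,4,7-trienoate | CCOC(=O)/C(C)=C/C(C)=C\[C@@H](C)/C=C(C)/I | intermediate
18 | (2E,4Z,6R,7E)-8-iodo-2,4,6-trimethylnona-2,4,7-trien-1-ol | OC/C(C)=C/C(C)=C\[C@@H](C)/C=C(C)/I | intermediate
19 | (E)-(2-bromovinyl)benzene | Br/C=C/c1ccccc1 | starting material
20 | ethynylmagnesium bromide | C#C[Mg]Br | starting material (reagent)
21 | (E)-but-1-en-3-yn-1-ylbenzene | C#C/C=C/c1ccccc1 | intermediate
22 | trimethylaluminium | C[Al](C)C | starting material (reagent)
23 | [(1E,3E)-4-iodo-3-methylbuta-1,3-dien-1-yl]benzene | I/C=C(C)/C=C/c1ccccc1 | intermediate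
24 | [(1E,3E)-3-methylhexa-1,3-dien-5-yn-1-yl]benzene | C#C/C=C(C)/C=C/c1ccccc1 | intermediate
25 | (2E,4Z,6S,7E,9E,11E,13E)-2,4,6,8,10,12-hexamethyl-14-phenyltetradeca-2,4,7,9,11,13-hexaen-1-ol | OC/C(C)=C/C(C)=C\[C@@H](C)/C=C(C)/C=C(C)/C=C(C)/C=C/c1ccccc1 | intermediate
26 | (2E,4Z,6S,7E,9E,11E,13E)-2,4,6,8,10,12-hexamethyl-14-phenyltetradeca-2,4,7,9,11,13-hexaenal | O=C/C(C)=C/C(C)=C\[C@@H](C)/C=C(C)/C=C(C)/C=C(C)/C=C/c1ccccc1 | intermediate (not isolated)
27 | (1R,3aR,4R,5S,7aS)-1,3,4,5,7-pentamethyl-5-[(1E,3E)-2-methyl-4-phenylbuta-1,3-dien-1-yl]-3a,4,5,7a-tetrahydro-1H-indene-4-carbaldehyde | CC1=C[C@](C)(/C=C(C)/C=C/c2ccccc2)[C@](C)(C=O)[C@H]2C(C)=C[C@@H](C)[C@H]12 | intermediate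
28 | sodium chlorite | [O-]Cl=O.[Na+] | starting material (reagent)
29 | 27-nor-zyggomphic acid B, (1R,3aR,4R,5S,7aS)-1,3,4,5,7-pentamethyl-5-[(1E,3E)-2-methyl-4-phenylbuta-1,3-dien-1-yl]-3a,4,5,7a-tetrahydro-1H-indene-4-carboxylic acid | CC1=C[C@](C)(/C=C(C)/C=C/c2ccccc2)[C@](C)(C(=O)O)[C@H]2C(C)=C[C@@H](C)[C@H]12 | target

**Step count**
Total: 17 steps. Longest linear sequence: 14 (steps 1–11, 15, 16, 17); the west fragment (steps 12–14) is a 3-step branch.

**Three steps most likely to fail, with fallbacks**
1. Step 16 (IMDA). The concerns are trans-fused/CHO-endo versus cis-fused selectivity, and slow formation of the vicinal quaternary C4–C5 bond relative to 1,5-H shift or polyene decomposition. Fallback: cyclise a truncated substrate first. Couple 18 with the alane from carboalumination of TBS-propargyl ether, so the diene terminus carries Me and CH2OTBS. Run the oxidation/IMDA there, where Me2AlCl catalysis is tolerated and enforces the CHO-endo mode. Then build the side chain on the bicycle: CH2OTBS → CHO → Corey–Fuchs/MeI → propynyl → hydrozirconation → Negishi coupling with (E)-β-bromostyrene.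
2. Step 15 (hindered trisubstituted–trisubstituted Negishi coupling with a free alkoxide; competing methyl transfer; polyene sensitivity). Fallback: reverse polarity and timing. Convert 24 to the trienyl iodide (carboalumination/I2), hydrozirconate alkyne 8 and couple it in situ (ZnCl2, Pd) to give the tetraene TBS ether, then carry the tetraene through steps 6–11.
3. Steps 7–8 (epimerisation or conjugation of aldehyde 12; Z/E ratio). Fallback: swap the roles of the two termini by starting from (S)-Roche ester. Run the Z-selective step on the robust TBS-Roche aldehyde (Still–Gennari, or Zhao iodo-olefination followed by Negishi coupling with carboaluminated propargyl alcohol, which gives the dienol directly). Make the E-vinyl iodide last, so the labile aldehyde only sees non-basic Corey–Fuchs conditions.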